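The route rests on cutting the C2–C3 bond of the pyran ring (ring C). The feature exploited is that C2 sits between O1 and the ring B aryl group, so O1–C2 can be carried as an aryl 4-oxybenzoate ester, while C4–C3 is an ortho-allyl group placed on C4a of the phloroglucinol ring (ring A) by Claisen rearrangement. A titanium-alkylidene olefinic-ester cyclisation (ring-closing carbonyl–olefin metathesis) joins the ester carbon and the internal allyl carbon in one operation as the C2=C3 enol ether of a 2-aryl-4H-chromene. The precursor is an open-chain aryl benzoate with no ring C. Asymmetric hydrogenation then sets 2S, and the aryl 1,2-diketone is added at C8 through iodide, alkyne and oxidation.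

Key step: step 5

Assumptions: the enantiomer of the phosphinooxazoline ligand in step 6 is chosen, by trial on a model substrate, to deliver hydrogen to the face of C2=C3 that gives 2S; 4-(methoxymethoxy)benzoic acid and 1-ethynyl-4-(methoxymethoxy)benzene are taken as catalogue compounds.

Step 1
Reactants: 1 phloroglucinol
Product: 2 3,5-bis(methoxymethoxy)phenol
Conditions: MOMCl (2.0 equiv), iPr2NEt (2.2 equiv), DMF, 0 °C → rt; bis-ether separated by chromatography from mono- and tris-ether
Reagents that add atoms: chloromethyl methyl ether (MOMCl), COCCl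
Why: Williamson-type O-alkylation of the threefold-symmetric triol with a hard acetal chloride should give a statistical mixture from which the bis-ether is isolated, the mono-ether being recycled.

Step 2
Reactants: 2 3,5-bis(methoxymethoxy)phenol, 3 allyl bromide
Product: 4 1-(allyloxy)-3,5-bis(methoxymethoxy)benzene
Conditions: K2CO3, acetone, reflux
Reagents that add atoms: none
Why: Williamson ether synthesis on the single free phenol, which becomes O1 of the target.

Step 3
Reactants: 4 1-(allyloxy)-3,5-bis(methoxymethoxy)benzene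
Product: 5 2-allyl-3,5-bis(methoxymethoxy)phenol
Conditions: PhNEt2, 190 °C, sealed tube
Reagents that add atoms: none
Why: Aromatic Claisen rearrangement; the two ortho positions are equivalent, so a single regioisomer should form, with the allyl group (future C4 and C3) on the future C4a and the phenol released for acylation.

Step 4
Reactants: 5 2-allyl-3,5-bis(methoxymethoxy)phenol, 6 4-(methoxymethoxy)benzoic acid
Product: 7 2-allyl-3,5-bis(methoxymethoxy)phenyl 4-(methoxymethoxy)benzoate
Conditions: DCC, DMAP (cat.), CH2Cl2, 0 °C → rt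
Reagents that add atoms: none
Why: Steglich esterification of the only free phenol attaches the future C2 together with ring B to O1.

Step 5
Reactants: 7 2-allyl-3,5-bis(methoxymethoxy)phenyl 4-(methoxymethoxy)benzoate
Product: 8 5,7-bis(methoxymethoxy)-2-[4-(methoxymethoxy)phenyl]-4H-chromene
Conditions: TiCl4, TMEDA, Zn dust, PbCl2 (cat.), CH3CHBr2, THF–CH2Cl2, 0 → 65 °C; product handled on basic alumina
Reagents that add atoms: none
Why: The low-valent titanium ethylidene made in the flask exchanges with the terminal allyl olefin (propene is lost) to put a titanium alkylidene on C3, which adds [2+2] to the ester carbonyl C2=O and cycloreverts to the C2=C3 enol ether and a titanium oxo species. The closest known reaction type is the olefinic-ester cyclisation with the Takai–Utimoto reagent, a ring-closing carbonyl–olefin metathesis. Ring C closes in a 6-exo mode at the carbonyl carbon, the C=O bond lying outside the forming benzo-fused six-membered ring. No stereocentre is formed, since C2 becomes the sp2 enol-ether carbon whose configuration is set in step 6. The step needs cyclisation to win over plain ethylidenation of the ester, which the monosubstituted terminal olefin (fast alkylidene exchange) and the ortho relation of allyl group and ester oxygen should secure. No other carbonyl group is present, and the aryl MOM ethers should tolerate the TMEDA-complexed titanium reagent.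

Step 6
Reactants: 8 5,7-bis(methoxymethoxy)-2-[4-(methoxymethoxy)phenyl]-4H-chromene
Product: 9 (2S)-5,7-bis(methoxymethoxy)-2-[4-(methoxymethoxy)phenyl]chromane
Conditions: H2 (50 bar), [Ir(cod)(tBu-PHOX)]BArF (2 mol %; ligand enantiomer as required for 2S; BArF = B[3,5-(CF3)2C6H3]4), CH2Cl2, rt
Reagents that add atoms: none
Why: Iridium-catalysed asymmetric hydrogenation of a trisubstituted cyclic enol ether (a 2-aryl-4H-chromene) with a chiral P,N-ligand cation, in which the ligand pocket selects one face of C2=C3 and so sets C2 as S, while aryl acetals are not touched.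

Step 7
Reactants: 9 (2S)-5,7-bis(methoxymethoxy)-2-[4-(methoxymethoxy)phenyl]chromane
Product: 10 (2S)-8-iodo-5,7-bis(methoxymethoxy)-2-[4-(methoxymethoxy)phenyl]chromane
Conditions: NIS (1.0 equiv), DMF, 0 °C → rt, dark
Reagents that add atoms: N-iodosuccinimide (NIS), O=C1CCC(=O)N1I
Why: Electrophilic aromatic iodination on the only trioxygenated ring (ring A), where C8 (between O1 and the C7 ether) is less shielded than C6 (between two MOM ethers), in line with the known C8 halogenation of 5,7-di-O-alkyl flavans.

Step 8
Reactants: 10 (2S)-8-iodo-5,7-bis(methoxymethoxy)-2-[4-(methoxymethoxy)phenyl]chromane, 11 1-ethynyl-4-(methoxymethoxy)benzene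
Product: 12 (2S)-5,7-bis(methoxymethoxy)-2-[4-(methoxymethoxy)phenyl]-8-{[4-(methoxymethoxy)phenyl]ethynyl}chromane
Conditions: PdCl2(PPh3)2 (5 mol %), CuI (10 mol %), Et3N–DMF, 70 °C
Reagents that add atoms: none
Why: Sonogashira coupling of an aryl iodide, reactive enough to overcome the two ortho oxygen substituents, brings in both diketone carbons and the fourth aryl ring at once.

Step 9
Reactants: 12 (2S)-5,7-bis(methoxymethoxy)-2-[4-(methoxymethoxy)phenyl]-8-{[4-(methoxymethoxy)phenyl]ethynyl}chromane
Product: 13 1-{(2S)-5,7-bis(methoxymethoxy)-2-[4-(methoxymethoxy)phenyl]chroman-8-yl}-2-[4-(methoxymethoxy)phenyl]ethane-1,2-dione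
Conditions: KMnO4, NaHCO3, acetone–H2O, 0 °C → rt
Reagents that add atoms: potassium permanganate (KMnO4), [K+].[O-][Mn](=O)(=O)=O
Why: Permanganate oxidation of a diaryl alkyne to the 1,2-diketone through a cyclic manganate ester, which involves no electrophilic π-activation (so O1 and the C7 ether cannot cyclise onto the alkyne) and is buffered against benzilic acid rearrangement.

Step 10
Reactants: 13 1-{(2S)-5,7-bis(methoxymethoxy)-2-[4-(methoxymethoxy)phenyl]chroman-8-yl}-2-[4-(methoxymethoxy)phenyl]ethane-1,2-dione
Product: 14 1-[(2S)-5,7-dihydroxy-2-(4-hydroxyphenyl)chroman-8-yl]-2-(4-hydroxyphenyl)ethane-1,2-dione (CNP0332855.1)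
Conditions: HCl (2 M in MeOH), THF, rt → 40 °C
Reagents that add atoms: none
Why: Acid-catalysed acetal exchange with methanol should remove all four MOM groups, while the C2–O1 benzylic ether, its oxygen deactivated by the C8 carbonyl, should stay closed under this mild acid, so C2 keeps its configuration.

Compound list
1 | phloroglucinol (benzene-1,3,5-triol) | Oc1cc(O)cc(O)c1 | starting material
2 | 3,5-bis(methoxymethoxy)phenol | COCOc1cc(O)cc(OCOC)c1 | intermediate
3 | allyl bromide (3-bromoprop-1-ene) | C=CCBr | starting material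
4 | 1-(allyloxy)-3,5-bis(methoxymethoxy)benzene | C=CCOc1cc(OCOC)cc(OCOC)c1 | intermediate
5 | 2-allyl-3,5-bis(methoxymethoxy)phenol | C=CCc1c(O)cc(OCOC)cc1OCOC | intermediate
6 | 4-(methoxymethoxy)benzoic acid | COCOc1ccc(cc1)C(O)=O | starting material
7 | 2-allyl-3,5-bis(methoxymethoxy)phenyl 4-(methoxymethoxy)benzoate | C=CCc1c(OC(=O)c2ccc(OCOC)cc2)cc(OCOC)cc1OCOC | intermediate
8 | 5,7-bis(methoxymethoxy)-2-[4-(methoxymethoxy)phenyl]-4H-chromene | COCOc1ccc(cc1)C1=CCc2c(O1)cc(OCOC)cc2OCOC | intermediate
9 | (2S)-5,7-bis(methoxymethoxy)-2-[4-(methoxymethoxy)phenyl]chromane | COCOc1cc(OCOC)c2c(c1)O[C@H](c1ccc(OCOC)cc1)CC2 | intermediate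
10 | (2S)-8-iodo-5,7-bis(methoxymethoxy)-2-[4-(methoxymethoxy)phenyl]chromane | COCOc1cc(OCOC)c2c(c1I)O[C@H](c1ccc(OCOC)cc1)CC2 | intermediate
11 | 1-ethynyl-4-(methoxymethoxy)benzene | C#Cc1ccc(OCOC)cc1 | starting material
12 | (2S)-5,7-bis(methoxymethoxy)-2-[4-(methoxymethoxy)phenyl]-8-{[4-(methoxymethoxy)phenyl]ethynyl}chromane | COCOc1cc(OCOC)c2c(c1C#Cc1ccc(OCOC)cc1)O[C@H](c1ccc(OCOC)cc1)CC2 | intermediate
13 | 1-{(2S)-5,7-bis(methoxymethoxy)-2-[4-(methoxymethoxy)phenyl]chroman-8-yl}-2-[4-(methoxymethoxy)phenyl]ethane-1,2-dione | COCOc1cc(OCOC)c2c(c1C(=O)C(=O)c1ccc(OCOC)cc1)O[C@H](c1ccc(OCOC)cc1)CC2 | intermediate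
14 | 1-[(2S)-5,7-dihydroxy-2-(4-hydroxyphenyl)chroman-8-yl]-2-(4-hydroxyphenyl)ethane-1,2-dione | O=C(C(=O)c1c(O)cc(O)c2c1O[C@H](c1ccc(O)cc1)CC2)c1ccc(O)cc1 | target

Total step count: 10. Longest linear sequence: 10 steps (1 → 14); compounds 3, 6 and 11 enter as purchased materials.

Steps most likely to fail

Step 5. The titanium ethylidene may olefinate the ester without first exchanging with the allyl group, leaving an open-chain enol ether, or residual Lewis acidity may strip MOM groups. The fallback sets out from 7 and comes back at 8. The ester is methylenated with the Tebbe reagent Cp2Ti(μ-CH2)(μ-Cl)AlMe2 (pyridine, THF–toluene, −40 °C → rt) to the acyclic enol ether 2-allyl-3,5-bis(methoxymethoxy)phenyl 1-[4-(methoxymethoxy)phenyl]ethenyl ether F1. This isolated diene is then closed by ruthenium-carbene ring-closing metathesis with the second-generation Grubbs catalyst RuCl2(=CHPh)(PCy3)(SIMes) (toluene, 70 °C, loss of ethene), which forms the same C2=C3 bond and gives 8.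

Step 6. The catalyst may discriminate poorly between the two faces of C2=C3, or the acidic iridium hydride may hydrate or ionise the enol ether before it is reduced. The fallback sets out from 8 and comes back at 9, keeping the C2–C3 bond made in step 5. The enol ether is hydrolysed (oxalic acid, wet THF, 0 °C, conditions that leave aryl MOM ethers intact) to the ketone 3-[2-hydroxy-4,6-bis(methoxymethoxy)phenyl]-1-[4-(methoxymethoxy)phenyl]propan-1-one F2. Asymmetric transfer hydrogenation with RuCl(p-cymene)[(R,R)-TsDPEN] in HCO2H–Et3N should give the alcohol (1R)-3-[2-hydroxy-4,6-bis(methoxymethoxy)phenyl]-1-[4-(methoxymethoxy)phenyl]propan-1-ol F3. Mitsunobu etherification (PPh3, DIAD, THF, 0 °C) then closes O1–C2 with inversion to give the 2S flavan 9.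

Step 9. Permanganate may over-oxidise (cleavage of the diketone, attack at the benzylic C2–H or C4–H bonds or at ring A), or the shielded alkyne may not react. The fallback sets out from 12 and comes back at 13. Semi-hydrogenation (H2, Pd/CaCO3 poisoned with Pb(OAc)2, quinoline, EtOAc) should give the stilbene (2S)-5,7-bis(methoxymethoxy)-2-[4-(methoxymethoxy)phenyl]-8-{(Z)-2-[4-(methoxymethoxy)phenyl]ethenyl}chromane F4. Dihydroxylation (OsO4 cat., NMO, acetone–H2O) gives the diol 1-{(2S)-5,7-bis(methoxymethoxy)-2-[4-(methoxymethoxy)phenyl]chroman-8-yl}-2-[4-(methoxymethoxy)phenyl]ethane-1,2-diol F5, as a mixture at the two carbinol carbons that is of no consequence. Swern oxidation (DMSO, (COCl)2, Et3N, CH2Cl2, −78 °C) of both carbinols gives 13.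

Further compounds
F1 | step 5 | 2-allyl-3,5-bis(methoxymethoxy)phenyl 1-[4-(methoxymethoxy)phenyl]ethenyl ether | C=CCc1c(OC(=C)c2ccc(OCOC)cc2)cc(OCOC)cc1OCOC
F2 | step 6 | 3-[2-hydroxy-4,6-bis(methoxymethoxy)phenyl]-1-[4-(methoxymethoxy)phenyl]propan-1-one | O=C(CCc1c(O)cc(OCOC)cc1OCOC)c1ccc(OCOC)cc1
F3 | step 6 | (1R)-3-[2-hydroxy-4,6-bis(methoxymethoxy)phenyl]-1-[4-(methoxymethoxy)phenyl]propan-1-ol | O[C@H](CCc1c(O)cc(OCOC)cc1OCOC)c1ccc(OCOC)cc1
F4 | step 9 | (2S)-5,7-bis(methoxymethoxy)-2-[4-(methoxymethoxy)phenyl]-8-{(Z)-2-[4-(methoxymethoxy)phenyl]ethenyl}chromane | COCOc1cc(OCOC)c2c(c1/C=C\c1ccc(OCOC)cc1)O[C@H](c1ccc(OCOC)cc1)CC2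
F5 | step 9 | 1-{(2S)-5,7-bis(methoxymethoxy)-2-[4-(methoxymethoxy)phenyl]chroman-8-yl}-2-[4-(methoxymethoxy)phenyl]ethane-1,2-diol (mixture at the carbinol carbons) | COCOc1cc(OCOC)c2c(c1C(O)C(O)c1ccc(OCOC)cc1)O[C@H](c1ccc(OCOC)cc1)CC2
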